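The readings were generated by integration for substances that don't exist; scatter was added.

Time comes first: red runs 25 h, ten times as long as the last south-east reading at 2.50 h, and violet runs 30 h. The question is where such a flask stops.

| flask | D | remark | time |
|---|---|---|---|
| south-east | 2.2 M | run made earlier |  |
| red | 1.5 M |  | 25 h |
| violet | 1.5 M |  | 30 h |

south-east run (percent of the D charged)

| time / h | X / % | D / % | Q / % | E / % |
|---|---|---|---|---|
| 0.200 | 23.2 | 64.5 | 1.3 | 11.0 |
| 0.417 | 34.3 | 48.2 | 2.8 | 14.9 |
| 0.667 | 41.1 | 39.1 | 3.5 | 15.1 |
| 1.33 | 47.4 | 31.7 | 6.1 | 15.0 |
| 2.50 | 50.6 | 28.7 | 6.5 | 14.2 |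

(standard deviation of a reading: 0.5 percentage points)

- a species is counted by the D in it: one X counts as two

1. which of these there is most of at the end, counted by the D in it, red (D / X / Q / E)
2. which of these there is most of at the end, counted by the D in it, violet (D / X / Q / E)
3. the largest of these amounts at the end, in percent of the D charged, red
4. the largest of these amounts at the end, in percent of the D charged, violet

Had the south-east run stopped at its last reading? Not quite: X rose 3.2 percentage points over the last interval, so a number read there is a low mark.

Does Q leak away for good? That is the weak spot. Q gained 2.6 points and then 0.4 points, the last gain less than the scatter of 0.5 points. So I take Q as standing still, at the risk of a slow leak the readings hide.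

Then what are the chances of one D unit? It sits either in X or in a pool of D, E and Q. The last south-east reading gives 0.471 L mol⁻¹ for the pairing number, cX in molecules over the square of cD + cE + cQ.

And at 1.5 M? My reckoning: the same pairing number puts 44.1% in X in red and in violet, with somewhat more possible from the low mark. D keeps its share of the pool, 32.5%, which X exceeds.

The forecast also names X in red and X in violet, but at 34.5% and 32.5%, less than my figure. Its ground: “I take Q as irreversible and second order in D”.

The flask gives X in red and X in violet, at 46.7% and 46.7%.

    D ⇌ E (K = 0.460, k = 0.920 h⁻¹)
    2 D ⇌ X (K = 1.50 L mol⁻¹, k = 0.440 L mol⁻¹ h⁻¹)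
    E ⇌ Q (K = 0.420, k = 1.00 h⁻¹)

Both flasks are at rest, the usual term being thermodynamic control. Red holds 46.7% X after 12.5 h, 46.7% after 25.0 h and 46.7% after 250 h, so ten times the time changes nothing. Violet holds 46.7% X after 300 h, and Q stays at 6.23%. The slowest mode of violet has a half-life of 1.08 h, far shorter than its run. The pairing number's 44.1% lies 2.6 points under the flask.

A neighbour flask is violet with 0.60 M of D, and for it the pairing number gives 28.7% in X. Computed, that neighbour holds 31.2% in X, and D leads it with more, 41.6%.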